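**Strategy.** The 33-membered lactone is cut at C17–C18 (C1 = carbonyl carbon, C32 = OCH2), a bond inside the unbroken run of 31 methylene groups and remote from the only functional group, the C1(=O)–O ester. Because the ring is strain-free and every carbon from C2 to C32 is a CH2, an alkene at C17=C18 can serve as a traceless closure site. The key step is a ring-closing olefin metathesis of the open-chain diene ester hexadec-15-en-1-yl octadec-17-enoate, which joins the two vinyl CH carbons as C17=C18 with loss of ethylene and is followed in the same pot by Ru-catalysed hydrogenation to the saturated macrolide.

Key step: step 3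

Remark: the target has no stereocentre and is achiral, so no stereocontrol is needed; all four starting materials (1, 2, 4 and the reagents) are taken to be catalogue chemicals.

**Step 1**
Reactants: 1 8-bromooctanoic acid; 2 6-bromohexan-1-ol
Product: 3 6-bromohexyl 8-bromooctanoate
Conditions: DCC (1.1 equiv), DMAP (0.1 equiv), CH2Cl2, 0 °C → rt
Reagents that add atoms: none
Why: Steglich esterification; the O-acylisourea of 1 is transferred by DMAP to the primary alcohol of 2, and both primary C–Br bonds are inert under these neutral conditions at room temperature.

**Step 2**
Reactants: 3 6-bromohexyl 8-bromooctanoate; 4 10-bromodec-1-ene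
Product: 6 hexadec-15-en-1-yl octadec-17-enoate, via dec-9-en-1-ylmagnesium bromide 5 (not isolated)
Conditions: 4 (2.6 equiv), Mg, THF, rt → 45 °C; then added slowly to 3, Li2CuCl4 (5 mol%), NMP (4 equiv per C–Br), THF, 0 °C → rt; aq. NH4Cl
Reagents that add atoms: none
Why: Twofold copper-catalysed sp3–sp3 Grignard–alkyl bromide coupling (Kochi-type, NMP additive); the alkylcopper pathway at the two primary bromides should outpace 1,2-addition to the ester when the Grignard reagent is kept at low stationary concentration, and it lengthens the acyl arm by ten carbons to octadec-17-enoyl and the alkoxy arm to hexadec-15-enyl.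

**Step 3**
Reactants: 6 hexadec-15-en-1-yl octadec-17-enoate
Product: 8 oxacyclotritriacontan-2-one, via oxacyclotritriacont-18-en-2-one 7 (not isolated)
Conditions: (H2IMes)(PCy3)Cl2Ru=CHPh (5 mol%), ClCH2CH2Cl (1 mM final, 6 added by syringe pump), 50 °C, Ar sparge; then H2 (7 bar), 70 °C, same pot
Reagents that add atoms: none
Why: Ring-closing olefin metathesis by the metallacyclobutane mechanism: the Ru carbene loads onto one terminal vinyl group and the resulting alkylidene undergoes intramolecular [2+2]/retro-[2+2] with the other vinyl group, forming C17=C18 and expelling ethylene; under H2 the same ruthenium is converted into Ru–H species that saturate the new disubstituted alkene. The closest known reaction type is the macrolactone synthesis by RCM of ω-alkenyl ω-alkenoates followed by tandem ruthenium-catalysed hydrogenation. The 33-membered ring is closed as an end-to-end macrocyclisation of two monosubstituted alkenes, entropically disfavoured but strain-free. No stereocentre is formed, and the E/Z mixture of 7 converges on one product on hydrogenation. The step needs ring closure to win over acyclic diene metathesis oligomerisation and needs the double bonds to stay terminal before closure; high dilution with slow addition, ethylene removal and the reversibility of metathesis (which returns oligomers to the ring) should secure the first, while the moderate temperature and the all-methylene chain without allylic heteroatoms limit isomerisation. The lactone is the only other functional group and is inert to both the carbene and the hydride catalyst.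

**Compound list**
1 | 8-bromooctanoic acid | OC(=O)CCCCCCCBr | starting material
2 | 6-bromohexan-1-ol | OCCCCCCBr | starting material
3 | 6-bromohexyl 8-bromooctanoate | BrCCCCCCCC(=O)OCCCCCCBr | intermediate
4 | 10-bromodec-1-ene | C=CCCCCCCCCBr | starting material
5 | dec-9-en-1-ylmagnesium bromide | C=CCCCCCCCC[Mg]Br | intermediate (not isolated)
6 | hexadec-15-en-1-yl octadec-17-enoate | C=CCCCCCCCCCCCCCCCC(=O)OCCCCCCCCCCCCCCC=C | intermediate
7 | oxacyclotritriacont-18-en-2-one (E/Z mixture, geometry left open) | O=C1CCCCCCCCCCCCCCCC=CCCCCCCCCCCCCCCO1 | intermediate (not isolated)
8 | oxacyclotritriacontan-2-one (32-dotriacontanolide) | O=C1CCCCCCCCCCCCCCCCCCCCCCCCCCCCCCCO1 | target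

**Total step count:** 3
**Longest linear sequence:** 3 steps (1 → 3 → 6 → 8)

**Steps most likely to fail**

Step 3 (key step). Acyclic diene metathesis oligomerisation may compete with ring closure. Ruthenium hydride formed by catalyst decay may move the terminal double bonds along the chain before closure, so that propene instead of ethylene is lost and ring-contracted homologues arise. Hydrogenation at high dilution may stall. Fallback, setting out from 6: ozonolysis (O3, CH2Cl2, −78 °C; then Me2S) should give the dialdehyde 15-oxopentadecyl 17-oxoheptadecanoate F1, whose two formyl carbons are C17 and C18. Intramolecular McMurry coupling (TiCl3(DME)1.5, Zn–Cu, DME, reflux, syringe-pump addition) joins them as C17=C18 on the low-valent titanium surface, where no double-bond migration can occur and the aldehydes react faster than the ester. This comes back to the route at 7, which is then isolated and hydrogenated (H2, Pd/C, EtOAc, rt) to 8.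

Step 2. The Grignard reagent may add to the ester carbonyl, one of the two bromides may remain uncoupled, and reduction or elimination at C–Br may compete. Fallback, setting out from 1 and 2 (with 5 made as in step 2): the C–C couplings are moved ahead of ester formation. Acid 1, treated with 5 (one equivalent as sacrificial base, then Li2CuCl4 cat., THF, −20 °C → rt), should give octadec-17-enoic acid F2. Alcohol 2, treated in the same way, should give hexadec-15-en-1-ol F3. Esterification of F2 with F3 (DCC, DMAP, CH2Cl2) comes back to the route at 6.

Step 1. The O-acylisourea may rearrange to the unreactive N-acylurea, and DMAP may be slowly alkylated by the primary bromides. Fallback, setting out from 1: oxalyl chloride with catalytic DMF in CH2Cl2 gives 8-bromooctanoyl chloride F4, which acylates 2 in the presence of pyridine (CH2Cl2, 0 °C) and comes back to the route at 3.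

**Further compounds**
F1 | step 3 | 15-oxopentadecyl 17-oxoheptadecanoate | O=CCCCCCCCCCCCCCCCC(=O)OCCCCCCCCCCCCCCC=O
F2 | step 2 | octadec-17-enoic acid | C=CCCCCCCCCCCCCCCCC(=O)O
F3 | step 2 | hexadec-15-en-1-ol | OCCCCCCCCCCCCCCC=C
F4 | step 1 | 8-bromooctanoyl chloride | ClC(=O)CCCCCCCBr
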